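**Strategy.** Kazinol K is divided at the bond between ring A and its benzylic CH2 (Negishi union of a ring B propylzinc with a ring A bromide) and, above all, across the pyran ring. The key step treats the aryl–O1–C2(CH3)2 unit of ring B as a cationic 2-oxa-diene (C4a=C8a–O1+=C2): an aryl isopropenyl ether, ionised through its HCl adduct, takes up C3 and C4 from trimethyl(vinyloxy)silane by Mukaiyama addition at C2 and Friedel–Crafts closure at C4a, then loses silanol, giving the 2H-chromene in one flask. It exploits the tertiary ether carbon C2 and the fact that C4a is the only free carbon ortho to O1, C8 carrying the protected hydroxyl.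

Key step: step 5

Assumption: 2-bromo-4,5-dihydroxybenzaldehyde (1) and 4,6-dibromoresorcinol (13) are treated as purchasable; the target is achiral, so no stereocentre has to be set.

Step 1
Reactants: 1 2-bromo-4,5-dihydroxybenzaldehyde
Product: 2 2-bromo-4-hydroxy-5-[(triisopropylsilyl)oxy]benzaldehyde
Conditions: NaH (2.1 equiv), DMF, 0 °C; TIPSCl (1.0 equiv), 0 °C to rt; dilute aq. HCl to pH 5
Reagents that add atoms: chlorotriisopropylsilane, CC(C)[Si](Cl)(C(C)C)C(C)C
Why: Regioselective silyl ether formation through the catecholate dianion, in which the oxygen meta to the formyl group is the more nucleophilic and the para oxygen gives the better stabilised phenoxide, so kinetic attack and any later silyl migration should both place the silyl group on O-5.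

Step 2
Reactants: 2 2-bromo-4-hydroxy-5-[(triisopropylsilyl)oxy]benzaldehyde
Product: 3 2-bromo-4-(prop-1-en-2-yloxy)-5-[(triisopropylsilyl)oxy]benzaldehyde
Conditions: isopropenyl-B(pin) (2 equiv), Cu(OAc)2 (0.2 equiv), pyridine, 4 Å MS, O2 (1 atm), CH2Cl2, rt
Reagents that add atoms: isopropenylboronic acid pinacol ester, CC(=C)B1OC(C)(C)C(C)(C)O1
Why: Chan–Lam oxidative C–O coupling of a phenol with an alkenylboronate runs at room temperature under weakly basic conditions, should leave aryl bromide, aldehyde and silyl ether untouched, and is done while the para-formyl group still holds the phenoxide on O-4 so that the two catechol oxygens cannot be scrambled.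

Step 3
Reactants: 3 2-bromo-4-(prop-1-en-2-yloxy)-5-[(triisopropylsilyl)oxy]benzaldehyde
Product: 4 ethyl (E)-3-{2-bromo-4-(prop-1-en-2-yloxy)-5-[(triisopropylsilyl)oxy]phenyl}prop-2-enoate
Conditions: Ph3P=CHCO2Et (1.3 equiv), toluene, 80 °C
Reagents that add atoms: ethyl (triphenylphosphoranylidene)acetate, CCOC(=O)C=P(c1ccccc1)(c1ccccc1)c1ccccc1
Why: Wittig olefination with a stabilised ylide should give the (E)-acrylate under neutral conditions that the acid-labile enol ether and the silyl ether tolerate.

Step 4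
Reactants: 4 ethyl (E)-3-{2-bromo-4-(prop-1-en-2-yloxy)-5-[(triisopropylsilyl)oxy]phenyl}prop-2-enoate
Product: 5 ethyl 3-{2-bromo-4-(prop-1-en-2-yloxy)-5-[(triisopropylsilyl)oxy]phenyl}propanoate
Conditions: Cu(OAc)2 (5 mol %), 1,2-bis(diphenylphosphino)benzene (5 mol %), (EtO)2MeSiH (2 equiv), t-BuOH (2 equiv), toluene, rt
Reagents that add atoms: none
Why: Phosphine-ligated copper hydride (Stryker-type conjugate reduction) delivers hydride only to the β-carbon of the enoate, so aryl bromide, isopropenyl ether and silyl ether should survive where heterogeneous hydrogenation would not be selective.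

Step 5
Reactants: 5 ethyl 3-{2-bromo-4-(prop-1-en-2-yloxy)-5-[(triisopropylsilyl)oxy]phenyl}propanoate
Product: 9 ethyl 3-{5-bromo-2,2-dimethyl-8-[(triisopropylsilyl)oxy]-2H-chromen-6-yl}propanoate, via chloro ether 6 (not isolated), via aryloxy aldehyde 7 (not isolated), via silyloxychroman 8 (not isolated)
Conditions: HCl (1.0 equiv, 2 M in Et2O), CH2Cl2, −78 °C; then CH2=CHOSiMe3 (3 equiv), TMSOTf (0.3 equiv), −78 °C to rt
Reagents that add atoms: trimethyl(vinyloxy)silane, C=CO[Si](C)(C)C
Why: Proposed new method: HCl should convert the enol ether completely into the tertiary α-chloro ether 6, which TMSOTf ionises to the O-aryl oxocarbenium ion ArO+=C(CH3)2 (a cationic 2-oxa-diene spanning C4a=C8a–O1=C2); the silyl enol ether adds through its CH2 terminus to C2 (Mukaiyama-type addition, new bond C2–C3), and the aldehyde or silyloxocarbenium carbon of 7 is then attacked by ring carbon C4a in a 6-exo-trig Friedel–Crafts hydroxyalkylation (new bond C4–C4a), so the pyran ring closes as a stepwise formal [4+2]. Acid-promoted loss of trimethylsilanol from 8 through the benzylic cation stabilised by O1 then gives the C3=C4 double bond, the only elimination possible because β-hydrogens sit at C3 alone. The closest known reaction types are the oxa-Povarov reaction (aryl oxocarbenium ion plus alkene to chromans by Prins addition then Friedel–Crafts closure), the Mukaiyama addition of silyl enol ethers to oxocarbenium ions from α-halo ethers and acetals, and the acid cyclodehydration of 3-aryloxy aldehydes to 2H-chromenes; new are the acetone-derived aryl oxocarbenium ion and the merger into one flask. The only stereocentre formed (C4 of 8) is destroyed by the elimination, so no stereocontrol is needed. Regioselectivity of ring closure is secured because, of the two positions ortho to the ether oxygen, one carries the silyloxy group, which also turns the oxocarbenium carbon toward C4a; chemoselectivity (no self-condensation through the nucleophilic enol ether form of 5, no reaction at the ester) is secured by pre-forming 6 and using the far more nucleophilic silyl enol ether in excess at low temperature.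

Step 6
Reactants: 9 ethyl 3-{5-bromo-2,2-dimethyl-8-[(triisopropylsilyl)oxy]-2H-chromen-6-yl}propanoate
Product: 10 ethyl 3-{2,2-dimethyl-5-(3-methylbut-2-en-1-yl)-8-[(triisopropylsilyl)oxy]-2H-chromen-6-yl}propanoate
Conditions: prenylSnBu3 (1.5 equiv), Pd(PPh3)4 (5 mol %), LiCl, DMF, 100 °C
Reagents that add atoms: tributyl(3-methylbut-2-en-1-yl)stannane, CCCC[Sn](CCCC)(CCCC)CC=C(C)C
Why: Migita–Kosugi–Stille coupling in which reductive elimination from the allyl palladium intermediate should occur at the unhindered CH2 terminus, a preference reinforced by the doubly ortho-flanked aryl group, giving the linear prenyl arene without fluoride that would endanger the silyl ether.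

Step 7
Reactants: 10 ethyl 3-{2,2-dimethyl-5-(3-methylbut-2-en-1-yl)-8-[(triisopropylsilyl)oxy]-2H-chromen-6-yl}propanoate
Product: 11 3-{2,2-dimethyl-5-(3-methylbut-2-en-1-yl)-8-[(triisopropylsilyl)oxy]-2H-chromen-6-yl}propan-1-ol
Conditions: DIBAL-H (2.5 equiv), CH2Cl2, −78 to 0 °C; Rochelle salt work-up
Reagents that add atoms: none
Why: Hydride reduction of the ester to the primary alcohol by DIBAL-H, to which the aryl silyl ether and the three kinds of alkene are inert.

Step 8
Reactants: 11 3-{2,2-dimethyl-5-(3-methylbut-2-en-1-yl)-8-[(triisopropylsilyl)oxy]-2H-chromen-6-yl}propan-1-ol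
Product: 12 {[6-(3-iodopropyl)-2,2-dimethyl-5-(3-methylbut-2-en-1-yl)-2H-chromen-8-yl]oxy}triisopropylsilane
Conditions: I2, PPh3, imidazole, CH2Cl2, 0 °C to rt
Reagents that add atoms: iodine, II
Why: Appel-type iodination (Garegg–Samuelsson conditions) replaces the primary hydroxyl by iodide under imidazole-buffered, acid-free conditions that should spare the prenyl and chromene double bonds.

Step 9
Reactants: 13 4,6-dibromobenzene-1,3-diol
Product: 14 1,5-dibromo-2,4-bis[(triisopropylsilyl)oxy]benzene
Conditions: TIPSCl (2.4 equiv), imidazole, DMF, 40 °C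
Reagents that add atoms: chlorotriisopropylsilane, CC(C)[Si](Cl)(C(C)C)C(C)C
Why: Standard imidazole-promoted silylation of both phenols gives base-stable, fluoride-labile ethers matching the protecting group of ring B.

Step 10
Reactants: 14 1,5-dibromo-2,4-bis[(triisopropylsilyl)oxy]benzene
Product: 15 1-bromo-5-(2-methylbut-3-en-2-yl)-2,4-bis[(triisopropylsilyl)oxy]benzene
Conditions: 14 (2 equiv), prenyl-B(pin) (1 equiv), Pd(OAc)2 (2 mol %), γ-selective biaryl phosphine ligand (4 mol %), aq. K3PO4, THF, 40 °C
Reagents that add atoms: 4,4,5,5-tetramethyl-2-(3-methylbut-2-en-1-yl)-1,3,2-dioxaborolane, CC(C)=CCB1OC(C)(C)C(C)(C)O1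
Why: Suzuki–Miyaura coupling of an allylboronate in its γ-selective mode, in which SE2' transmetalation places palladium on the tertiary carbon and fast reductive elimination forges the aryl–C(CH3)2 bond of the 1,1-dimethylallyl group, while the excess of the symmetric dibromide should hold the reaction at the mono stage.

Step 11
Reactants: 12 {[6-(3-iodopropyl)-2,2-dimethyl-5-(3-methylbut-2-en-1-yl)-2H-chromen-8-yl]oxy}triisopropylsilane; 15 1-bromo-5-(2-methylbut-3-en-2-yl)-2,4-bis[(triisopropylsilyl)oxy]benzene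
Product: 17 tris(triisopropylsilyl) ether of Kazinol K, via alkylzinc iodide 16 (not isolated)
Conditions: Zn dust (activated), LiCl, THF, 40 °C; then 15, Pd(OAc)2 (3 mol %), SPhos (6 mol %), THF, 50 °C
Reagents that add atoms: none
Why: Negishi coupling in which LiCl-assisted zinc insertion gives the primary alkylzinc iodide 16 without touching alkenes or silyl ethers, and the bulky electron-rich biaryl phosphine should make reductive elimination outrun β-hydride elimination in the sp3–sp2 bond formation.

Step 12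
Reactants: 17 tris(triisopropylsilyl) ether of Kazinol K
Product: 18 Kazinol K
Conditions: TBAF (3.5 equiv), AcOH (3.5 equiv), THF, 0 °C to rt
Reagents that add atoms: none
Why: Fluoride-mediated desilylation cleaves the three aryl silyl ethers, and the acetic acid buffer keeps the electron-rich phenols protonated so that neither air oxidation nor cyclisation onto the neighbouring allyl groups should occur.

**Compound list**

1 | 2-bromo-4,5-dihydroxybenzaldehyde | O=Cc1cc(O)c(O)cc1Br | starting material
2 | 2-bromo-4-hydroxy-5-[(triisopropylsilyl)oxy]benzaldehyde | O=Cc1cc(O[Si](C(C)C)(C(C)C)C(C)C)c(O)cc1Br | intermediate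
3 | 2-bromo-4-(prop-1-en-2-yloxy)-5-[(triisopropylsilyl)oxy]benzaldehyde | O=Cc1cc(O[Si](C(C)C)(C(C)C)C(C)C)c(OC(C)=C)cc1Br | intermediate
4 | ethyl (E)-3-{2-bromo-4-(prop-1-en-2-yloxy)-5-[(triisopropylsilyl)oxy]phenyl}prop-2-enoate | CCOC(=O)/C=C/c1cc(O[Si](C(C)C)(C(C)C)C(C)C)c(OC(C)=C)cc1Br | intermediate
5 | ethyl 3-{2-bromo-4-(prop-1-en-2-yloxy)-5-[(triisopropylsilyl)oxy]phenyl}propanoate | CCOC(=O)CCc1cc(O[Si](C(C)C)(C(C)C)C(C)C)c(OC(C)=C)cc1Br | intermediate
6 | ethyl 3-{2-bromo-4-[(2-chloropropan-2-yl)oxy]-5-[(triisopropylsilyl)oxy]phenyl}propanoate (α-chloro ether, not isolated) | CCOC(=O)CCc1cc(O[Si](C(C)C)(C(C)C)C(C)C)c(OC(C)(C)Cl)cc1Br | intermediate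
7 | ethyl 3-{2-bromo-4-[(2-methyl-4-oxobutan-2-yl)oxy]-5-[(triisopropylsilyl)oxy]phenyl}propanoate (β-aryloxy aldehyde, not isolated) | CCOC(=O)CCc1cc(O[Si](C(C)C)(C(C)C)C(C)C)c(OC(C)(C)CC=O)cc1Br | intermediate
8 | ethyl 3-{5-bromo-2,2-dimethyl-8-[(triisopropylsilyl)oxy]-4-[(trimethylsilyl)oxy]-3,4-dihydro-2H-chromen-6-yl}propanoate (racemic, not isolated) | CCOC(=O)CCc1cc(O[Si](C(C)C)(C(C)C)C(C)C)c2OC(C)(C)CC(O[Si](C)(C)C)c2c1Br | intermediate
9 | ethyl 3-{5-bromo-2,2-dimethyl-8-[(triisopropylsilyl)oxy]-2H-chromen-6-yl}propanoate | CCOC(=O)CCc1cc(O[Si](C(C)C)(C(C)C)C(C)C)c2OC(C)(C)C=Cc2c1Br | intermediate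
10 | ethyl 3-{2,2-dimethyl-5-(3-methylbut-2-en-1-yl)-8-[(triisopropylsilyl)oxy]-2H-chromen-6-yl}propanoate | CCOC(=O)CCc1cc(O[Si](C(C)C)(C(C)C)C(C)C)c2OC(C)(C)C=Cc2c1CC=C(C)C | intermediate
11 | 3-{2,2-dimethyl-5-(3-methylbut-2-en-1-yl)-8-[(triisopropylsilyl)oxy]-2H-chromen-6-yl}propan-1-ol | OCCCc1cc(O[Si](C(C)C)(C(C)C)C(C)C)c2OC(C)(C)C=Cc2c1CC=C(C)C | intermediate
12 | {[6-(3-iodopropyl)-2,2-dimethyl-5-(3-methylbut-2-en-1-yl)-2H-chromen-8-yl]oxy}triisopropylsilane | ICCCc1cc(O[Si](C(C)C)(C(C)C)C(C)C)c2OC(C)(C)C=Cc2c1CC=C(C)C | intermediate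
13 | 4,6-dibromobenzene-1,3-diol | Oc1cc(O)c(Br)cc1Br | starting material
14 | 1,5-dibromo-2,4-bis[(triisopropylsilyl)oxy]benzene | CC(C)[Si](Oc1cc(O[Si](C(C)C)(C(C)C)C(C)C)c(Br)cc1Br)(C(C)C)C(C)C | intermediate
15 | 1-bromo-5-(2-methylbut-3-en-2-yl)-2,4-bis[(triisopropylsilyl)oxy]benzene | C=CC(C)(C)c1cc(Br)c(O[Si](C(C)C)(C(C)C)C(C)C)cc1O[Si](C(C)C)(C(C)C)C(C)C | intermediate
16 | (3-{2,2-dimethyl-5-(3-methylbut-2-en-1-yl)-8-[(triisopropylsilyl)oxy]-2H-chromen-6-yl}propyl)zinc iodide (not isolated) | I[Zn]CCCc1cc(O[Si](C(C)C)(C(C)C)C(C)C)c2OC(C)(C)C=Cc2c1CC=C(C)C | intermediate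
17 | tris(triisopropylsilyl) ether of Kazinol K | C=CC(C)(C)c1cc(CCCc2cc(O[Si](C(C)C)(C(C)C)C(C)C)c3OC(C)(C)C=Cc3c2CC=C(C)C)c(O[Si](C(C)C)(C(C)C)C(C)C)cc1O[Si](C(C)C)(C(C)C)C(C)C | intermediate
18 | Kazinol K | C=CC(C)(C)c1cc(CCCc2cc(O)c3c(c2CC=C(C)C)C=CC(C)(C)O3)c(O)cc1O | target

**Step count.** Total: 12 steps. Longest linear sequence: 10 steps (steps 1 to 8, then 11 and 12).

**Steps most likely to fail**

Step 5 (proposed new method). The oxocarbenium ion may be lost to proton loss and self-condensation or to oligomerisation of the silyl enol ether. The β-aryloxy aldehyde may shed the phenol by retro-oxa-Michael fragmentation before it cyclises. Ring closure ortho to bromine may also be too slow. The fallback uses known chemistry, sets out from 2 and comes back at 9. Phenol 2 is alkylated with 3-chloro-3-methylbut-1-yne (DBU, catalytic CuCl2, MeCN, 0 °C) to 2-bromo-4-[(2-methylbut-3-yn-2-yl)oxy]-5-[(triisopropylsilyl)oxy]benzaldehyde F1. Heating in N,N-diethylaniline at about 180 °C brings about the aromatic propargyl Claisen rearrangement, 1,5-hydrogen shift and oxa-6π electrocyclisation to 5-bromo-2,2-dimethyl-8-[(triisopropylsilyl)oxy]-2H-chromene-6-carbaldehyde F2, again with only one free ortho carbon available. Wittig olefination as in step 3 gives ethyl (E)-3-{5-bromo-2,2-dimethyl-8-[(triisopropylsilyl)oxy]-2H-chromen-6-yl}prop-2-enoate F3, and copper hydride conjugate reduction as in step 4 returns 9.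

Step 10. Oxidative addition and reductive elimination beside the bulky silyloxy group may be slow. Isomerisation of the allyl palladium intermediate may leak to the linear isomer, and the second bromide may couple as well. The fallback sets out from 14 and comes back at 15. Palladium-catalysed α-arylation of the Reformatsky reagent BrZnC(CH3)2CO2CH3 with an excess of 14 (Pd(dba)2, P(t-Bu)3, THF) gives methyl 2-{5-bromo-2,4-bis[(triisopropylsilyl)oxy]phenyl}-2-methylpropanoate F4. DIBAL-H at −78 °C reduces it to 2-{5-bromo-2,4-bis[(triisopropylsilyl)oxy]phenyl}-2-methylpropanal F5, and methylenation with Ph3P=CH2 returns 15.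

Step 6. Oxidative addition into the doubly ortho-flanked C–Br bond may be sluggish and give way to protodebromination, and allylic transposition during prenyl transfer may give the branched isomer. The fallback sets out from 9 and comes back at 10. Stille coupling with the smaller, faster-transferring allyltributylstannane gives ethyl 3-{2,2-dimethyl-5-(prop-2-en-1-yl)-8-[(triisopropylsilyl)oxy]-2H-chromen-6-yl}propanoate F6. Cross-metathesis of F6 with 2-methyl-2-butene (second-generation Grubbs catalyst, CH2Cl2, 40 °C) then builds the trisubstituted alkene and returns 10.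

**Further compounds**

F1 | step 5 | 2-bromo-4-[(2-methylbut-3-yn-2-yl)oxy]-5-[(triisopropylsilyl)oxy]benzaldehyde | O=Cc1cc(O[Si](C(C)C)(C(C)C)C(C)C)c(OC(C)(C)C#C)cc1Br
F2 | step 5 | 5-bromo-2,2-dimethyl-8-[(triisopropylsilyl)oxy]-2H-chromene-6-carbaldehyde | O=Cc1cc(O[Si](C(C)C)(C(C)C)C(C)C)c2OC(C)(C)C=Cc2c1Br
F3 | step 5 | ethyl (E)-3-{5-bromo-2,2-dimethyl-8-[(triisopropylsilyl)oxy]-2H-chromen-6-yl}prop-2-enoate | CCOC(=O)/C=C/c1cc(O[Si](C(C)C)(C(C)C)C(C)C)c2OC(C)(C)C=Cc2c1Br
F4 | step 10 | methyl 2-{5-bromo-2,4-bis[(triisopropylsilyl)oxy]phenyl}-2-methylpropanoate | COC(=O)C(C)(C)c1cc(Br)c(O[Si](C(C)C)(C(C)C)C(C)C)cc1O[Si](C(C)C)(C(C)C)C(C)C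
F5 | step 10 | 2-{5-bromo-2,4-bis[(triisopropylsilyl)oxy]phenyl}-2-methylpropanal | O=CC(C)(C)c1cc(Br)c(O[Si](C(C)C)(C(C)C)C(C)C)cc1O[Si](C(C)C)(C(C)C)C(C)C
F6 | step 6 | ethyl 3-{2,2-dimethyl-5-(prop-2-en-1-yl)-8-[(triisopropylsilyl)oxy]-2H-chromen-6-yl}propanoate | CCOC(=O)CCc1cc(O[Si](C(C)C)(C(C)C)C(C)C)c2OC(C)(C)C=Cc2c1CC=C
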